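(The data come from a simulation with made-up constants, and the scatter is random.)

How much starting material and target would stand after 40 h in Friday's, Wednesday's and Saturday's flasks, and which would lead?

common to all: starting material 40 mM

|  | second substrate | protic impurity | free enzyme | remark | time |
|---|---|---|---|---|---|
| ochre | 60 mM | 8 mM | 30 µM | run made earlier |  |
| red | 60 mM | 8 mM | 100 µM | run made earlier |  |
| Friday's | 60.0 mM | 8.00 mM | 40 µM |  | 40 h |
| Wednesday's | 60.0 mM | 8.00 mM | 80 µM |  | 40 h |
| Saturday's | 60.0 mM | 8.00 mM | 160 µM |  | 40 h |

| run | time / h | starting material / % | target / % | loaded enzyme / % | second complex / % |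
|---|---|---|---|---|---|
| ochre | 1.50 | 82.5 | 3.1 | 0 | 0 |
| ochre | 2.50 | 77.4 | 3.9 | 0 | 1.4 |
| ochre | 4.00 | 72.6 | 5.2 | 1.0 | 0 |
| ochre | 6.00 | 70.1 | 9.4 | 0.1 | 0 |
| ochre | 8.00 | 68.7 | 8.8 | 0.1 | 0.3 |
| ochre | 12.0 | 64.9 | 13.8 | 0 | 0.8 |
| ochre | 20.0 | 57.2 | 20.7 | 0.7 | 1.4 |
| red | 3.00 | 68.8 | 12.6 | 0 | 0 |
| red | 6.00 | 59.7 | 19.2 | 0.9 | 0.2 |
| red | 8.00 | 55.7 | 23.9 | 0.8 | 0.2 |
| red | 12.0 | 47.4 | 32.5 | 0.4 | 0.4 |
| red | 15.0 | 44.3 | 34.9 | 0 | 0 |
| red | 20.0 | 39.8 | 40.9 | 0 | 0 |

(standard deviation of a reading: 1 percentage point)

- a species is counted by the starting material in it: one spent catalyst counts as two
- the numbers in the tables scatter with a standard deviation of 1 percentage point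
- reactions considered so far: starting material + free enzyme <-> first complex; first complex -> loaded enzyme + first product; second substrate + loaded enzyme <-> second complex; second complex -> free enzyme + target; starting material + protic impurity -> quenched substrate; 2 first complex -> spent catalyst

- which of these there is most of at the end, counted by the starting material in it, Friday's (loaded enzyme / target / starting material / second complex)
- which of these there is most of at the end, counted by the starting material in it, Wednesday's (loaded enzyme / target / starting material / second complex)
- which of these there is most of at the end, counted by the starting material in it, Saturday's (loaded enzyme / target / starting material / second complex)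
- amount of the one of these that there is most of at the end, in percent of the starting material charged, Friday's
- amount of the one of these that there is most of at the end, in percent of the starting material charged, Wednesday's
- amount of the one of these that there is most of at the end, in percent of the starting material charged, Saturday's

I first asked which charges had to be known well. The protic impurity came first. It is charged at less than the starting material, so I took it to be consumed, each impurity removing one starting material. Every 0.400 mM of error in its charge would therefore shift the outcome by 1 percentage point, as much as the scatter of a reading. The second substrate mattered little for the total, since its charge exceeds that of the starting material. The enzyme's direct share was also small: one starting material per enzyme gives 0.400% on Saturday's, less than the scatter.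

So I treated the bound material as a correction and defined the quench ceiling, the fraction of the charge left to share between starting material and target: one minus impurity charge over starting-material charge, 80.0%. The red run's last readings sum to 80.7%.

The leader is whichever stands above the middle of the ceiling, 40.0%. I assumed the split followed enzyme charge times hours. Friday's then equals 16.0 h of the red run, which gave starting material 43.4% and target 36.6%. Wednesday's and Saturday's equal 32.0 h and 64.0 h, beyond the red run's 20.0 h, where starting material already read 39.8%, level with that middle within the scatter. For those two flasks I claimed target in the lead, without a figure.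

The forecast gave starting material at 44% for Friday's, target at 50% for Wednesday's and target at 64% for Saturday's, noting that “starting material plus target levels off near 80%”. Friday's gave starting material at 43.5%, Wednesday's gave target at 49.6%, and Saturday's gave target at 63.4%.

    starting material + free enzyme ⇌ first complex (K = 21.0 M⁻¹, k = 170 M⁻¹ s⁻¹)
    first complex → loaded enzyme + first product (k = 0.0310 s⁻¹)
    second substrate + loaded enzyme ⇌ second complex (K = 16.0 M⁻¹, k = 18.0 M⁻¹ s⁻¹)
    second complex → free enzyme + target (k = 0.0290 s⁻¹)
    starting material + protic impurity → quenched substrate (k = 0.00690 M⁻¹ s⁻¹)
    2 first complex → spent catalyst (k = 7.70 M⁻¹ s⁻¹)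

Wednesday's starting material and target came to 79.8% against the ceiling of 80.0%, with 20.0% as quenched substrate. The difference in free enzyme is the main reason Saturday's starting material stood at 16.3%: with Friday's enzyme charge the same recipe keeps 43.5%. In the neighbour of Wednesday's charged with 160 mM of starting material, the ceiling reckons to 95.0%, and that flask held 82.9% starting material and 12.0% target, together 94.9%.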